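**Retrosynthetic overview**

1. Target ⇐ 19: singlet oxygen adds across C1/C3 of a 3‑silyloxycyclopentadiene and puts in C1–OH, C3=O and the C4=C5 double bond at the very end; before that only C8 ketone reduction and the two acylations (C8 angelate, C11 acetate).
2. Seven‑membered ring ⇐ (4+3) cycloaddition of a 2‑silyloxyallyl (oxyallyl) cation, the enolonium form of a methyl ketone (C7–C8–C9 and C11 from mesityl oxide), with the s‑cis silyloxydiene C10=C1–C5=C6 built on a cyclopentanone. The C9–C10 bond joins two normally nucleophilic carbons; C6–C7 closes the ring; C6, C7 and C10 are set together.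
3. Diene ⇐ 3‑ethoxy‑2‑methylcyclopent‑2‑enone: α′‑aldol condensation with acetaldehyde (C10, C14), dithiane formyl‑anion addition with Stork–Danheiser transposition (C6), then 1,4‑hydrosilylation.
4. Ring order: the five‑membered ring is bought; the seven‑membered ring is closed in the (4+3) step. The absolute configuration comes from a CBS reduction that resolves the racemic cycloadduct.

Assumption: guaiane numbering is used for all bicyclic compounds (five‑membered ring C1–C5 with the C15 methyl on C4; seven‑membered ring C1, C5–C10 with the C14 methyl on C10; C11 is the carbinol carbon on C7; β is the face of the C10 methyl), and 3‑ethoxy‑2‑methylcyclopent‑2‑en‑1‑one is taken as a catalogue compound.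

Compounds 10, 14 and 15 are racemic; the enantiomer that is carried on is drawn. From 16 on all compounds are single enantiomers.

**Route**

Step 1
Reactants: 1 3‑ethoxy‑2‑methylcyclopent‑2‑en‑1‑one; 2 acetaldehyde
Product: 5 (5E)‑3‑ethoxy‑5‑ethylidene‑2‑methylcyclopent‑2‑en‑1‑one, via aldol adduct 3 (not isolated), via aldol mesylate 4 (not isolated)
Conditions: LDA, THF, −78 °C; MeCHO; MsCl, −78 → 0 °C; DBU, rt
Reagents that add atoms: none
Why: Kinetic α′‑deprotonation of the vinylogous ester (Stork–Danheiser enolate), aldol addition to acetaldehyde, mesylation and E1cB elimination (aldol condensation) give the cross‑conjugated ethylidene ketone as the E isomer, because the methyl group avoids the carbonyl oxygen.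

Step 2
Reactants: 5 (5E)‑3‑ethoxy‑5‑ethylidene‑2‑methylcyclopent‑2‑en‑1‑one; 6 1,3‑dithiane
Product: 8 (4E)‑3‑(1,3‑dithian‑2‑yl)‑4‑ethylidene‑2‑methylcyclopent‑2‑en‑1‑one, via dithianyl carbinol 7 (not isolated)
Conditions: 6, n‑BuLi, THF, −30 °C; 5, −78 °C; then 1 M HCl, THF, rt
Reagents that add atoms: water, O (the new C3 carbonyl oxygen)
Why: 2‑Lithio‑1,3‑dithiane (Corey–Seebach formyl anion equivalent) adds 1,2 to the vinylogous ester carbonyl, and acid then ionises the tertiary allylic alcohol and hydrolyses the ethoxy‑stabilised cation (Stork–Danheiser 1,3‑carbonyl transposition), so that C6 arrives at the aldehyde oxidation level on the β‑carbon of the new enone.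

Step 3
Reactants: 8 (4E)‑3‑(1,3‑dithian‑2‑yl)‑4‑ethylidene‑2‑methylcyclopent‑2‑en‑1‑one
Product: 9 (5E)‑5‑ethylidene‑2‑methyl‑3‑oxocyclopent‑1‑ene‑1‑carbaldehyde
Conditions: MeI, CaCO3, MeCN–H2O (4:1), 40 °C; product used crude
Reagents that add atoms: water, O
Why: Alkylative hydrolysis of the allylic 1,3‑dithiane (S‑methylation, then hydrolysis of the sulfonium) unmasks the aldehyde under buffered, non‑oxidising conditions that leave the dienone untouched.

Step 4
Reactants: 9 (5E)‑5‑ethylidene‑2‑methyl‑3‑oxocyclopent‑1‑ene‑1‑carbaldehyde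
Product: 10 rac‑(2S,3E,4E)‑3‑{[tert‑butyl(dimethyl)silyl]oxymethylidene}‑4‑ethylidene‑2‑methylcyclopentan‑1‑one
Conditions: t‑BuMe2SiH, RhCl(PPh3)3 (2 mol%), PhH, 50 °C
Reagents that add atoms: tert‑butyldimethylsilane, CC(C)(C)[SiH](C)C
Why: Rhodium‑catalysed 1,4‑hydrosilylation of the enal (Ojima type; monohydrosilanes add 1,4) delivers hydride to C4, β to the more reactive aldehyde, through the s‑cis oxa‑π‑allyl rhodium species, so the silyloxy group ends syn to C4 (E enol ether, the "outside" position of the s‑cis diene), which is also the less strained isomer once C4 is sp3; C4 is formed racemic.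

Step 5
Reactants: 11 4‑methylpent‑3‑en‑2‑one (mesityl oxide)
Product: 12 rac‑1‑(3,3‑dimethyloxiran‑2‑yl)ethan‑1‑one
Conditions: 30% H2O2, NaOH (cat.), MeOH, 0 °C
Reagents that add atoms: hydrogen peroxide, OO
Why: Weitz–Scheffer nucleophilic epoxidation of the enone (conjugate addition of hydroperoxide, then ring closure) gives the racemic α,β‑epoxy ketone.

Step 6
Reactants: 12 rac‑1‑(3,3‑dimethyloxiran‑2‑yl)ethan‑1‑one
Product: 13 rac‑{[1‑(3,3‑dimethyloxiran‑2‑yl)ethenyl]oxy}(trimethyl)silane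
Conditions: LDA, THF, −78 °C; TMSCl
Reagents that add atoms: chlorotrimethylsilane, C[Si](C)(C)Cl
Why: The methyl group is the only enolisable position, so kinetic deprotonation and O‑silylation give the epoxy enol silane, which is the latent 2‑silyloxyallyl cation.

Step 7
Reactants: 10 rac‑(2S,3E,4E)‑3‑{[tert‑butyl(dimethyl)silyl]oxymethylidene}‑4‑ethylidene‑2‑methylcyclopentan‑1‑one; 13 rac‑{[1‑(3,3‑dimethyloxiran‑2‑yl)ethenyl]oxy}(trimethyl)silane
Product: 15 rac‑(6R,7R,10S)‑3,6‑bis(tert‑butyldimethylsilyloxy)‑11‑(trimethylsilyloxy)guaia‑1(5),3‑dien‑8‑one, via cycloadduct diketone 14 (not isolated)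
Conditions: 13 (2 equiv), TMSOTf (10 mol%), CH2Cl2, −78 °C; then Et3N, TBSOTf, −78 → −20 °C
Reagents that add atoms: tert‑butyldimethylsilyl trifluoromethanesulfonate, CC(C)(C)[Si](C)(C)OS(=O)(=O)C(F)(F)F
Why: Proposed new method: TMSOTf opens the epoxide of 13 to a 2‑silyloxyallyl (oxyallyl) cation, the enolonium form of the methyl ketone, whose CH2 terminus C9 (normally a nucleophilic α‑carbon) is attacked by C10, the nucleophilic γ‑carbon of silyl dienol ether 10, and whose other terminus C7 then closes onto the C6 oxocarbenium carbon, a (4+3) cycloaddition modelled on the silyl‑triflate‑catalysed (4+3) reactions of epoxy enol silanes with furan and cyclopentadiene; suprafacial addition of the W‑shaped cation in the compact mode to the diene face anti to the C4 methyl puts the outside C10 methyl, the outside C6 OTBS and the C7 side chain all cis (C6, C7, C10 set), and in‑situ soft enolisation of the doubly activated C3 ketone then gives the silyloxycyclopentadiene and erases C4.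

Step 8
Reactants: 15 rac‑(6R,7R,10S)‑3,6‑bis(tert‑butyldimethylsilyloxy)‑11‑(trimethylsilyloxy)guaia‑1(5),3‑dien‑8‑one
Product: 17 (6R,7R,8R,10S)‑3,6‑bis(tert‑butyldimethylsilyloxy)guaia‑1(5),3‑diene‑8,11‑diol, via C8 alcohol 16 (not isolated)
Conditions: (S)‑Me‑CBS (20 mol%), catecholborane (0.6 equiv), PhMe, −78 → −40 °C; then K2CO3, MeOH, 0 °C; ent‑15 recovered
Reagents that add atoms: none
Why: Corey–Bakshi–Shibata reduction treats the branched C7 side as the large group, so for the enantiomer drawn the reagent‑preferred face coincides with the substrate‑preferred α face (anti to the C7 substituent) and the 8β (8R) alcohol forms fast, while the mirror‑image ketone is mismatched and is recovered (kinetic resolution, at most 50% yield); basic methanolysis then removes only the tertiary trimethylsilyl ether.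

Step 9
Reactants: 17 (6R,7R,8R,10S)‑3,6‑bis(tert‑butyldimethylsilyloxy)guaia‑1(5),3‑diene‑8,11‑diol
Product: 18 (6R,7R,8R,10S)‑3,6‑bis(tert‑butyldimethylsilyloxy)‑11‑hydroxyguaia‑1(5),3‑dien‑8‑yl (2Z)‑2‑methylbut‑2‑enoate
Conditions: angelic acid, 2,4,6‑Cl3C6H2COCl, Et3N, PhMe, rt; then 17, 80 °C
Reagents that add atoms: angelic acid [(2Z)‑2‑methylbut‑2‑enoic acid], C/C=C(/C)C(=O)O
Why: Yamaguchi‑type mixed‑anhydride esterification run without DMAP acylates the secondary C8 hydroxyl and not the tertiary C11 hydroxyl, and keeps the Z (angelate) double bond from isomerising to the tiglate.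

Step 10
Reactants: 18 (6R,7R,8R,10S)‑3,6‑bis(tert‑butyldimethylsilyloxy)‑11‑hydroxyguaia‑1(5),3‑dien‑8‑yl (2Z)‑2‑methylbut‑2‑enoate
Product: 19 (6R,7R,8R,10S)‑11‑acetoxy‑3,6‑bis(tert‑butyldimethylsilyloxy)guaia‑1(5),3‑dien‑8‑yl (2Z)‑2‑methylbut‑2‑enoate
Conditions: Ac2O, DMAP, Et3N, CH2Cl2, 35 °C
Reagents that add atoms: acetic anhydride, CC(=O)OC(C)=O
Why: DMAP‑catalysed acyl transfer acetylates the only free hydroxyl, the unhindered tertiary C11 carbinol, under basic conditions that the silyl dienol ether survives.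

Step 11
Reactants: 19 (6R,7R,8R,10S)‑11‑acetoxy‑3,6‑bis(tert‑butyldimethylsilyloxy)guaia‑1(5),3‑dien‑8‑yl (2Z)‑2‑methylbut‑2‑enoate
Product: 22 (1R,6R,7S,8R,10S)‑11‑acetoxy‑1,6‑dihydroxy‑3‑oxoguai‑4‑en‑8‑yl (2Z)‑2‑methylbut‑2‑enoate (CNP0273287.1), via silylperoxy enone 20 (not isolated), via bis‑silyl ether 21 (not isolated)
Conditions: O2, TPP (cat.), hν, CH2Cl2, −78 °C; PPh3, −78 °C → rt; then HF·pyridine, THF, 0 °C → rt
Reagents that add atoms: oxygen (as singlet oxygen), O=O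
Why: Singlet oxygen adds [4+2] across C1 and C3 of the electron‑rich silyloxycyclopentadiene from the α face (opposite to the pseudo‑axial C6 OTBS and the C10 methyl), the endoperoxide collapses with silyl transfer to the γ‑silylperoxy enone, the phosphine reduces the O–O bond and HF·pyridine cleaves both silyl ethers, which sets C1 and creates the 3‑oxo‑4‑ene unit in one flask.

**Compound list**

1 | 3‑ethoxy‑2‑methylcyclopent‑2‑en‑1‑one | CCOC1=C(C)C(=O)CC1 | starting material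
2 | acetaldehyde | CC=O | starting material
3 | 3‑ethoxy‑5‑(1‑hydroxyethyl)‑2‑methylcyclopent‑2‑en‑1‑one (diastereomer mixture, present as lithium alkoxide) | CCOC1=C(C)C(=O)C(C(C)O)C1 | intermediate
4 | 1‑(4‑ethoxy‑3‑methyl‑2‑oxocyclopent‑3‑en‑1‑yl)ethyl methanesulfonate (diastereomer mixture) | CCOC1=C(C)C(=O)C(C(C)OS(C)(=O)=O)C1 | intermediate
5 | (5E)‑3‑ethoxy‑5‑ethylidene‑2‑methylcyclopent‑2‑en‑1‑one | CCOC1=C(C)C(=O)/C(=C/C)C1 | intermediate
6 | 1,3‑dithiane | C1CSCSC1 | starting material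
7 | rac‑(5E)‑1‑(1,3‑dithian‑2‑yl)‑3‑ethoxy‑5‑ethylidene‑2‑methylcyclopent‑2‑en‑1‑ol | CCOC1=C(C)C(O)(C2SCCCS2)/C(=C/C)C1 | intermediate
8 | (4E)‑3‑(1,3‑dithian‑2‑yl)‑4‑ethylidene‑2‑methylcyclopent‑2‑en‑1‑one | C/C=C1/C(C2SCCCS2)=C(C)C(=O)C1 | intermediate
9 | (5E)‑5‑ethylidene‑2‑methyl‑3‑oxocyclopent‑1‑ene‑1‑carbaldehyde | C/C=C1/C(C=O)=C(C)C(=O)C1 | intermediate
10 | rac‑(2S,3E,4E)‑3‑{[tert‑butyl(dimethyl)silyl]oxymethylidene}‑4‑ethylidene‑2‑methylcyclopentan‑1‑one | C/C=C1\CC(=O)[C@@H](C)/C1=C\O[Si](C)(C)C(C)(C)C | intermediate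
11 | 4‑methylpent‑3‑en‑2‑one (mesityl oxide) | CC(=O)C=C(C)C | starting material
12 | rac‑1‑(3,3‑dimethyloxiran‑2‑yl)ethan‑1‑one | CC(=O)C1OC1(C)C | intermediate
13 | rac‑{[1‑(3,3‑dimethyloxiran‑2‑yl)ethenyl]oxy}(trimethyl)silane | C=C(O[Si](C)(C)C)C1OC1(C)C | intermediate
14 | rac‑(4S,6R,7R,10S)‑6‑(tert‑butyldimethylsilyloxy)‑11‑(trimethylsilyloxy)guai‑1(5)‑ene‑3,8‑dione | O=C1C[C@H](C)C2=C([C@H](C)C(=O)C2)[C@H](O[Si](C)(C)C(C)(C)C)[C@@H]1C(C)(C)O[Si](C)(C)C | intermediate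
15 | rac‑(6R,7R,10S)‑3,6‑bis(tert‑butyldimethylsilyloxy)‑11‑(trimethylsilyloxy)guaia‑1(5),3‑dien‑8‑one | O=C1C[C@H](C)C2=C(C(C)=C(O[Si](C)(C)C(C)(C)C)C2)[C@H](O[Si](C)(C)C(C)(C)C)[C@@H]1C(C)(C)O[Si](C)(C)C | intermediate
16 | (6R,7R,8R,10S)‑3,6‑bis(tert‑butyldimethylsilyloxy)‑11‑(trimethylsilyloxy)guaia‑1(5),3‑dien‑8‑ol | O[C@@H]1C[C@H](C)C2=C(C(C)=C(O[Si](C)(C)C(C)(C)C)C2)[C@H](O[Si](C)(C)C(C)(C)C)[C@@H]1C(C)(C)O[Si](C)(C)C | intermediate
17 | (6R,7R,8R,10S)‑3,6‑bis(tert‑butyldimethylsilyloxy)guaia‑1(5),3‑diene‑8,11‑diol | O[C@@H]1C[C@H](C)C2=C(C(C)=C(O[Si](C)(C)C(C)(C)C)C2)[C@H](O[Si](C)(C)C(C)(C)C)[C@@H]1C(C)(C)O | intermediate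
18 | (6R,7R,8R,10S)‑3,6‑bis(tert‑butyldimethylsilyloxy)‑11‑hydroxyguaia‑1(5),3‑dien‑8‑yl (2Z)‑2‑methylbut‑2‑enoate | C/C=C(/C)C(=O)O[C@@H]1C[C@H](C)C2=C(C(C)=C(O[Si](C)(C)C(C)(C)C)C2)[C@H](O[Si](C)(C)C(C)(C)C)[C@@H]1C(C)(C)O | intermediate
19 | (6R,7R,8R,10S)‑11‑acetoxy‑3,6‑bis(tert‑butyldimethylsilyloxy)guaia‑1(5),3‑dien‑8‑yl (2Z)‑2‑methylbut‑2‑enoate | C/C=C(/C)C(=O)O[C@@H]1C[C@H](C)C2=C(C(C)=C(O[Si](C)(C)C(C)(C)C)C2)[C@H](O[Si](C)(C)C(C)(C)C)[C@@H]1C(C)(C)OC(C)=O | intermediate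
20 | (1R,6R,7R,8R,10S)‑11‑acetoxy‑6‑(tert‑butyldimethylsilyloxy)‑1‑(tert‑butyldimethylsilylperoxy)‑3‑oxoguai‑4‑en‑8‑yl (2Z)‑2‑methylbut‑2‑enoate | C/C=C(/C)C(=O)O[C@@H]1C[C@H](C)[C@]2(OO[Si](C)(C)C(C)(C)C)CC(=O)C(C)=C2[C@H](O[Si](C)(C)C(C)(C)C)[C@@H]1C(C)(C)OC(C)=O | intermediate
21 | (1R,6R,7R,8R,10S)‑11‑acetoxy‑1,6‑bis(tert‑butyldimethylsilyloxy)‑3‑oxoguai‑4‑en‑8‑yl (2Z)‑2‑methylbut‑2‑enoate | C/C=C(/C)C(=O)O[C@@H]1C[C@H](C)[C@]2(O[Si](C)(C)C(C)(C)C)CC(=O)C(C)=C2[C@H](O[Si](C)(C)C(C)(C)C)[C@@H]1C(C)(C)OC(C)=O | intermediate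
22 | (1R,6R,7S,8R,10S)‑11‑acetoxy‑1,6‑dihydroxy‑3‑oxoguai‑4‑en‑8‑yl (2Z)‑2‑methylbut‑2‑enoate (1α‑OH; 6β‑OH; 7β side chain; 8β‑angelate; 10β‑methyl) | C/C=C(/C)C(=O)O[C@@H]1C[C@H](C)[C@]2(O)CC(=O)C(C)=C2[C@H](O)[C@@H]1C(C)(C)OC(C)=O | target

**Step count**

Total: 11 steps. Longest linear sequence: 9 steps (steps 1, 2, 3, 4, 7, 8, 9, 10, 11); steps 5 and 6 make the second fragment.

**Three steps most likely to fail, with fallbacks**

Step 7 (the (4+3) cycloaddition). The risks are which diene terminus bonds first, compact versus extended approach (this decides C7), and the acid sensitivity of 10. The fallback replaces the oxyallyl cation by a rhodium vinylcarbenoid. It sets out from 10, which TBSOTf and Et3N convert into the achiral triene tert‑butyl{[(3Z,4E)‑3‑{[tert‑butyl(dimethyl)silyl]oxymethylidene}‑4‑ethylidene‑2‑methylcyclopent‑1‑en‑1‑yl]oxy}dimethylsilane F2. Cyclopropanation of its enol ether double bond with methyl 2‑diazo‑3‑(tert‑butyldimethylsilyloxy)but‑3‑enoate under Rh2(PTAD)4 (the catalyst enantiomer that gives the 6R,10S series), followed by divinylcyclopropane (Cope) rearrangement, gives methyl 3,6,8‑tris(tert‑butyldimethylsilyloxy)‑12,13‑dinorguaia‑1(5),3,7‑trien‑11‑oate (C6 OTBS and C10 methyl cis) F3. K2CO3 in MeOH at −20 °C cleaves only the C8 silyl enol ether, and NaBH4 reduces the rapidly epimerising β‑keto ester from the α face to methyl (6R,7R,8R,10S)‑3,6‑bis(tert‑butyldimethylsilyloxy)‑8‑hydroxy‑12,13‑dinorguaia‑1(5),3‑dien‑11‑oate F4. Excess MeMgBr then gives diol 17, where the route is rejoined; the catalyst sets the enantiomer, so the resolution of step 8 is not needed.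

Step 4 (1,4‑hydrosilylation). The risks are 1,2‑ versus 1,4‑addition, attack through the ketone, and the geometry of the enol ether. The fallback works under thermodynamic control in two operations. It sets out from 9: Zn in AcOH reduces the ene‑dione double bond to (2E)‑2‑ethylidene‑5‑methyl‑4‑oxocyclopentane‑1‑carbaldehyde F1, which is silylated at once (TBSOTf, Et3N, −78 °C; the aldehyde enolises first and the oxygen settles syn to the sp3 carbon C4). This returns to 10.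

Step 8 (kinetic resolution by CBS reduction). The risks are an insufficient rate difference between the enantiomers and the 50% ceiling. The fallback is a classical resolution. It sets out from 15: L‑selectride gives racemic 16, and esterification of its C8 hydroxyl with (S)‑O‑methylmandelic acid (DCC, DMAP) gives two diastereomers that are separated on silica; the one needed is (6R,7R,8R,10S)‑3,6‑bis(tert‑butyldimethylsilyloxy)‑11‑(trimethylsilyloxy)guaia‑1(5),3‑dien‑8‑yl (2S)‑2‑methoxy‑2‑phenylacetate F5. K2CO3 in MeOH removes the mandelate and the trimethylsilyl group and returns to 17.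

**Further compounds**

F1 | step 4 | (2E)‑2‑ethylidene‑5‑methyl‑4‑oxocyclopentane‑1‑carbaldehyde (racemic diastereomer mixture) | C/C=C1/C(C=O)C(C)C(=O)C1
F2 | step 7 | tert‑butyl{[(3Z,4E)‑3‑{[tert‑butyl(dimethyl)silyl]oxymethylidene}‑4‑ethylidene‑2‑methylcyclopent‑1‑en‑1‑yl]oxy}dimethylsilane | C/C=C1\CC(O[Si](C)(C)C(C)(C)C)=C(C)/C1=C\O[Si](C)(C)C(C)(C)C
F3 | step 7 | methyl 3,6,8‑tris(tert‑butyldimethylsilyloxy)‑12,13‑dinorguaia‑1(5),3,7‑trien‑11‑oate (6,10‑cis) | COC(=O)C1=C(O[Si](C)(C)C(C)(C)C)C[C@H](C)C2=C(C(C)=C(O[Si](C)(C)C(C)(C)C)C2)[C@@H]1O[Si](C)(C)C(C)(C)C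
F4 | step 7 | methyl (6R,7R,8R,10S)‑3,6‑bis(tert‑butyldimethylsilyloxy)‑8‑hydroxy‑12,13‑dinorguaia‑1(5),3‑dien‑11‑oate | O[C@@H]1C[C@H](C)C2=C(C(C)=C(O[Si](C)(C)C(C)(C)C)C2)[C@H](O[Si](C)(C)C(C)(C)C)[C@@H]1C(=O)OC
F5 | step 8 | (6R,7R,8R,10S)‑3,6‑bis(tert‑butyldimethylsilyloxy)‑11‑(trimethylsilyloxy)guaia‑1(5),3‑dien‑8‑yl (2S)‑2‑methoxy‑2‑phenylacetate | CO[C@H](C(=O)O[C@@H]1C[C@H](C)C2=C(C(C)=C(O[Si](C)(C)C(C)(C)C)C2)[C@H](O[Si](C)(C)C(C)(C)C)[C@@H]1C(C)(C)O[Si](C)(C)C)c1ccccc1
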